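**Retrosynthetic overview**

- Feature: in the 2H-chromene, the ring oxygen O1 is bonded to C8a, which lies para to the C6 acetyl group, so the O1–C8a bond can be made by displacing fluoride from an activated fluoroarene. The quaternary C2 (R) with its CH2–O-acyl arm is the imprint of a 2,2-disubstituted terminal epoxide opened at CH2.
- The last disconnection is the phenolic methoxymethyl (MOM) ether. The key disconnection cuts the ester CH2–O bond and the O1–C8a bond together, giving a Z-styrenyl epoxide and O-MOM ferulic acid. The pyran ring is the only ring formed; both benzene rings are bought.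
- The Z-styrenyl epoxide comes from Lindlar semi-hydrogenation of the product of a Sonogashira coupling between 1-(4-fluoro-3-iodo-5-methoxyphenyl)ethanone and (R)-2-ethynyl-2-methyloxirane.
- The aryl iodide comes from fluorine-directed ortho-lithiation and iodination of the dioxolane of 1-(4-fluoro-3-methoxyphenyl)ethanone. The alkyne comes from (R)-2-methylglycidol by oxidation and Ohira–Bestmann homologation, so the stereocentre is taken from the chiral pool and is never a reacting centre.
- The acid comes from ferulic acid by double methoxymethylation and saponification of the MOM ester.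

Key step: step 9

Assumption: commercial (R)-2-methylglycidol is taken as enantiopure (its 4-nitrobenzoate can be recrystallised beforehand if an upgrade is needed); its quaternary carbon becomes C2 (R) of the target without any bond to it being broken.

**Route**

Step 1
Reactants: 1 1-(4-fluoro-3-methoxyphenyl)ethanone
Product: 2 2-(4-fluoro-3-methoxyphenyl)-2-methyl-1,3-dioxolane
Conditions: HOCH2CH2OH, p-TsOH·H2O (catalytic), toluene, reflux, Dean–Stark
Reagents that add atoms: ethylene glycol, OCCO
Why: Acid-catalysed ketalisation with azeotropic removal of water masks the enolisable, electrophilic acetyl group as a dioxolane so that the arene tolerates an alkyllithium.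

Step 2
Reactants: 2 2-(4-fluoro-3-methoxyphenyl)-2-methyl-1,3-dioxolane
Product: 5 1-(4-fluoro-3-iodo-5-methoxyphenyl)ethanone, via aryllithium 3 (not isolated), via iodo ketal 4 (not isolated)
Conditions: n-BuLi, PMDTA, THF, −78 °C; I2, THF, −78 °C → rt; then 2 M aq HCl, THF, rt
Reagents that add atoms: iodine, II; water, O
Why: Directed ortho-metalation under acidity control (lithium saturated by PMDTA) should remove the ring hydrogen next to fluorine rather than the doubly flanked one between the methoxy group and the dioxolane-bearing carbon, −78 °C keeps the ortho-fluoroaryllithium from losing LiF to an aryne, iodinolysis gives the aryl iodide, and the acidic work-up hydrolyses the dioxolane back to the ketone.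

Step 3
Reactants: 6 (R)-2-methylglycidol
Product: 7 (2S)-2-methyloxirane-2-carbaldehyde
Conditions: Dess–Martin periodinane, NaHCO3, CH2Cl2, 0 °C → rt; filtered and carried on as a cold CH2Cl2 solution
Reagents that add atoms: none
Why: Dess–Martin oxidation under bicarbonate buffer converts the primary alcohol to the aldehyde without opening the acid-sensitive epoxide, and the quaternary α-carbon cannot epimerise (the descriptor changes to S only because the formyl group outranks the ring CH2).

Step 4
Reactants: 7 (2S)-2-methyloxirane-2-carbaldehyde
Product: 8 (2R)-2-ethynyl-2-methyloxirane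
Conditions: dimethyl (1-diazo-2-oxopropyl)phosphonate, K2CO3, MeOH, 0 °C → rt; volatile product kept as a titrated Et2O solution
Reagents that add atoms: dimethyl (1-diazo-2-oxopropyl)phosphonate, CC(=O)C(=[N+]=[N-])P(=O)(OC)OC
Why: Seyferth–Gilbert homologation with the Ohira–Bestmann reagent turns the non-enolisable aldehyde into the terminal alkyne under mild carbonate/methanol conditions that a 2,2-disubstituted epoxide should survive at or below room temperature, with the stereocentre uninvolved.

Step 5
Reactants: 5 1-(4-fluoro-3-iodo-5-methoxyphenyl)ethanone and 8 (2R)-2-ethynyl-2-methyloxirane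
Product: 9 1-[4-fluoro-3-methoxy-5-[2-[(2R)-2-methyloxiran-2-yl]ethynyl]phenyl]ethanone
Conditions: PdCl2(PPh3)2 (3 mol %), CuI (5 mol %), Et3N, THF, rt, degassed; 8 (1.3 equiv) added slowly
Reagents that add atoms: none
Why: Sonogashira coupling, in which the electron-poor aryl iodide adds to zerovalent palladium rapidly at room temperature (keeping the catalyst away from the propargylic C–O bond) and the copper acetylide delivers the alkynyl group, with ketone, aryl fluoride and epoxide as spectators.

Step 6
Reactants: 9 1-[4-fluoro-3-methoxy-5-[2-[(2R)-2-methyloxiran-2-yl]ethynyl]phenyl]ethanone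
Product: 10 1-[4-fluoro-3-methoxy-5-[(Z)-2-[(2R)-2-methyloxiran-2-yl]ethenyl]phenyl]ethanone
Conditions: H2 (1 atm), Pd/CaCO3 poisoned with Pb(OAc)2, quinoline, EtOAc, rt, stopped after one equivalent of H2; chromatography on Et3N-washed silica
Reagents that add atoms: none
Why: Lindlar semi-hydrogenation delivers both hydrogens syn from the poisoned palladium surface to give the Z alkene, the lead and quinoline poisons being there to suppress over-reduction and hydrogenolysis of the allylic C–O bond.

Step 7
Reactants: 11 ferulic acid
Product: 12 methoxymethyl (E)-3-[3-methoxy-4-(methoxymethoxy)phenyl]prop-2-enoate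
Conditions: MOMCl (2.5 equiv), iPr2NEt (3 equiv), CH2Cl2, 0 °C → rt
Reagents that add atoms: chloromethyl methyl ether, COCCl
Why: O-Alkylation of both the phenol and the carboxylic acid by the oxocarbenium-like chloromethyl ether (Williamson-type etherification and esterification) installs a phenol protecting group that is inert to base and to fluoride.

Step 8
Reactants: 12 methoxymethyl (E)-3-[3-methoxy-4-(methoxymethoxy)phenyl]prop-2-enoate
Product: 13 (E)-3-[3-methoxy-4-(methoxymethoxy)phenyl]prop-2-enoic acid
Conditions: LiOH·H2O, THF/H2O, 0 °C → rt; then 1 M HCl to pH 4, 0 °C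
Reagents that add atoms: lithium hydroxide, [Li+].[OH-]
Why: Saponification cleaves the activated acyl-acetal (MOM) ester while the aryl MOM ether is inert to hydroxide, and brief cold acidification to pH 4 should free the acid without touching the acetal.

Step 9
Reactants: 10 1-[4-fluoro-3-methoxy-5-[(Z)-2-[(2R)-2-methyloxiran-2-yl]ethenyl]phenyl]ethanone and 13 (E)-3-[3-methoxy-4-(methoxymethoxy)phenyl]prop-2-enoic acid
Product: 16 [(2R)-6-acetyl-8-methoxy-2-methyl-2H-chromen-2-yl]methyl (E)-3-[3-methoxy-4-(methoxymethoxy)phenyl]prop-2-enoate, via caesium carboxylate 14 (not isolated), via caesium alkoxide 15 (not isolated)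
Conditions: 13 (1.3 equiv), Cs2CO3 (2 equiv), 4 Å MS, DMSO, rt; then 10, 70–85 °C
Reagents that add atoms: none
Why: Cs2CO3 converts 13 into caesium carboxylate 14, which opens the epoxide of 10 by SN2 attack at the unsubstituted CH2, so the C2–O bond and the R configuration brought in with the methylglycidol stay untouched and no new stereocentre is created. The tertiary caesium alkoxide 15 released in this way is held by the Z alkene over the fluorine-bearing carbon (the future C8a), adds there to give a Meisenheimer anion delocalised into the para acetyl group, and expels fluoride (addition–elimination aromatic substitution). The pyran ring therefore closes by a 6-exo-trig addition to the arene carbon followed by elimination, forming O1–C8a after the ester CH2–O bond. The closest known reaction types are the opening of terminal epoxides at the less substituted carbon by carboxylates and the intramolecular displacement of fluoride from para-acyl fluoroarenes by alkoxides, run here as a domino sequence. The step needs the carboxylate to choose the epoxide CH2 over C8a, which should follow from the poor nucleophilicity of a carboxylate toward a fluoroarene carbon flanked by two ortho substituents. It also needs cyclisation to outrun acyl scrambling, which is expected because the 1,2-acyl shift to the tertiary oxygen is reversible and only the tertiary alkoxide reaches C8a through a six-membered transition state, so the equilibrating mixture should drain to 16.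

Step 10
Reactants: 16 [(2R)-6-acetyl-8-methoxy-2-methyl-2H-chromen-2-yl]methyl (E)-3-[3-methoxy-4-(methoxymethoxy)phenyl]prop-2-enoate
Product: 17 [(2R)-6-acetyl-8-methoxy-2-methyl-2H-chromen-2-yl]methyl (E)-3-(4-hydroxy-3-methoxyphenyl)prop-2-enoate (CNP0168033.1)
Conditions: 3 M aq HCl, THF, 40 °C
Reagents that add atoms: none
Why: Acid-catalysed acetal hydrolysis of the aryl MOM ether through an oxocarbenium ion frees the phenol, while the neopentyl-type cinnamate ester, the aryl ketone and the 2H-chromene (whose ring oxygen is tempered by the para acetyl group) should tolerate dilute acid at this temperature.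

**Compound list**

1 | 1-(4-fluoro-3-methoxyphenyl)ethanone | CC(=O)c1ccc(F)c(OC)c1 | starting material
2 | 2-(4-fluoro-3-methoxyphenyl)-2-methyl-1,3-dioxolane | CC1(OCCO1)c1ccc(F)c(OC)c1 | intermediate
3 | [2-fluoro-3-methoxy-5-(2-methyl-1,3-dioxolan-2-yl)phenyl]lithium (not isolated) | [Li]c1cc(cc(OC)c1F)C1(C)OCCO1 | intermediate
4 | 2-(4-fluoro-3-iodo-5-methoxyphenyl)-2-methyl-1,3-dioxolane (not isolated) | CC1(OCCO1)c1cc(I)c(F)c(OC)c1 | intermediate
5 | 1-(4-fluoro-3-iodo-5-methoxyphenyl)ethanone | CC(=O)c1cc(I)c(F)c(OC)c1 | intermediate
6 | (R)-2-methylglycidol, [(2R)-2-methyloxiran-2-yl]methanol | O1C[C@@]1(C)CO | starting material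
7 | (2S)-2-methyloxirane-2-carbaldehyde | O1C[C@@]1(C)C=O | intermediate
8 | (2R)-2-ethynyl-2-methyloxirane | O1C[C@@]1(C)C#C | intermediate
9 | 1-[4-fluoro-3-methoxy-5-[2-[(2R)-2-methyloxiran-2-yl]ethynyl]phenyl]ethanone | O1C[C@@]1(C)C#Cc1cc(C(C)=O)cc(OC)c1F | intermediate
10 | 1-[4-fluoro-3-methoxy-5-[(Z)-2-[(2R)-2-methyloxiran-2-yl]ethenyl]phenyl]ethanone | O1C[C@@]1(C)/C=C\c1cc(C(C)=O)cc(OC)c1F | intermediate
11 | ferulic acid, (E)-3-(4-hydroxy-3-methoxyphenyl)prop-2-enoic acid | COc1cc(/C=C/C(=O)O)ccc1O | starting material
12 | methoxymethyl (E)-3-[3-methoxy-4-(methoxymethoxy)phenyl]prop-2-enoate | COCOC(=O)/C=C/c1ccc(OCOC)c(OC)c1 | intermediate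
13 | (E)-3-[3-methoxy-4-(methoxymethoxy)phenyl]prop-2-enoic acid | COCOc1ccc(/C=C/C(=O)O)cc1OC | intermediate
14 | caesium (E)-3-[3-methoxy-4-(methoxymethoxy)phenyl]prop-2-enoate (not isolated) | COCOc1ccc(/C=C/C(=O)[O-])cc1OC.[Cs+] | intermediate
15 | caesium (2R,3Z)-4-(5-acetyl-2-fluoro-3-methoxyphenyl)-2-methyl-1-[(E)-3-[3-methoxy-4-(methoxymethoxy)phenyl]prop-2-enoyl]oxybut-3-en-2-olate (not isolated) | COCOc1ccc(/C=C/C(=O)OC[C@@]([O-])(C)/C=C\c2cc(C(C)=O)cc(OC)c2F)cc1OC.[Cs+] | intermediate
16 | [(2R)-6-acetyl-8-methoxy-2-methyl-2H-chromen-2-yl]methyl (E)-3-[3-methoxy-4-(methoxymethoxy)phenyl]prop-2-enoate | COCOc1ccc(/C=C/C(=O)OC[C@@]2(C)C=Cc3cc(C(C)=O)cc(OC)c3O2)cc1OC | intermediate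
17 | [(2R)-6-acetyl-8-methoxy-2-methyl-2H-chromen-2-yl]methyl (E)-3-(4-hydroxy-3-methoxyphenyl)prop-2-enoate (CNP0168033.1) | COc1cc(/C=C/C(=O)OC[C@@]2(C)C=Cc3cc(C(C)=O)cc(OC)c3O2)ccc1O | target

**Step count and risks**

Total step count: 10. Longest linear sequence: 6 steps (steps 1, 2, 5, 6, 9, 10; the branch from 6 through steps 3, 4, 5, 6, 9, 10 is equally long).

Steps most likely to fail:

1. Step 9. The carboxylate may open the hindered epoxide too slowly at temperatures where the liberated alkoxide instead scrambles acyl groups between molecules, adds to the cinnamate double bond, or cyclises through the migrated primary oxygen to a seven-membered ether. The fallback separates the two events into isolated, individually known operations. It sets out from 10 and 13: the epoxide is opened under buffered conditions (excess 13 with a substoichiometric amount of Cs2CO3 in DMSO at about 70 °C), so that each alkoxide is protonated as it forms and no fluoride chemistry can start. This should give (2R,3Z)-4-(5-acetyl-2-fluoro-3-methoxyphenyl)-2-hydroxy-2-methylbut-3-en-1-yl (E)-3-[3-methoxy-4-(methoxymethoxy)phenyl]prop-2-enoate F1, which is purified. The tertiary alcohol is then deprotonated with NaH in THF at 0 °C → rt, where intramolecular fluoride displacement should close the pyran ring. The fallback comes back to the route at 16.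

2. Step 5. Zerovalent palladium may insert into the propargylic C–O bond of the ethynyl epoxide (allenylpalladium formation and oligomerisation), the alkyne may homocouple, and the volatile alkyne may be lost on handling. The fallback keeps the epoxide masked during the palladium step. It sets out from 8, which is opened with LiCl and AcOH in THF at the CH2 carbon to (2R)-1-chloro-2-methylbut-3-yn-2-ol F2, a robust tertiary propargylic alcohol. This is coupled with 5 under the same PdCl2(PPh3)2/CuI/Et3N conditions to give 1-[3-[(3R)-4-chloro-3-hydroxy-3-methylbut-1-yn-1-yl]-4-fluoro-5-methoxyphenyl]ethanone F3. The epoxide is then re-closed with K2CO3 in MeOH by intramolecular Williamson etherification, the tertiary C–O bond being untouched throughout. The fallback comes back to the route at 9.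

3. Step 2. Metalation may occur at the wrong ring position (between the methoxy group and the dioxolane-bearing carbon), or the ortho-fluoroaryllithium may lose LiF to an aryne before it is trapped. The fallback replaces deprotonation by a sterically governed C–H functionalisation. It sets out from 2, which is borylated with B2pin2, [Ir(OMe)(cod)]2 and 4,4'-di-tert-butyl-2,2'-bipyridine in THF at 80 °C. The only ring C–H without an ortho substituent larger than fluorine is the one next to fluorine, so this should give 2-[2-fluoro-3-methoxy-5-(2-methyl-1,3-dioxolan-2-yl)phenyl]-4,4,5,5-tetramethyl-1,3,2-dioxaborolane F4. Iododeboronation with CuI, 1,10-phenanthroline and KI in MeOH/H2O under air then converts the C–B bond into the C–I bond. The fallback comes back to the route at iodo ketal 4, which is hydrolysed to 5 with aqueous HCl as in the last stage of step 2.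

**Further compounds**

F1 | step 9 | (2R,3Z)-4-(5-acetyl-2-fluoro-3-methoxyphenyl)-2-hydroxy-2-methylbut-3-en-1-yl (E)-3-[3-methoxy-4-(methoxymethoxy)phenyl]prop-2-enoate | COCOc1ccc(/C=C/C(=O)OC[C@@](O)(C)/C=C\c2cc(C(C)=O)cc(OC)c2F)cc1OC
F2 | step 5 | (2R)-1-chloro-2-methylbut-3-yn-2-ol | ClC[C@@](O)(C)C#C
F3 | step 5 | 1-[3-[(3R)-4-chloro-3-hydroxy-3-methylbut-1-yn-1-yl]-4-fluoro-5-methoxyphenyl]ethanone | ClC[C@@](O)(C)C#Cc1cc(C(C)=O)cc(OC)c1F
F4 | step 2 | 2-[2-fluoro-3-methoxy-5-(2-methyl-1,3-dioxolan-2-yl)phenyl]-4,4,5,5-tetramethyl-1,3,2-dioxaborolane | CC1(OCCO1)c1cc(B2OC(C)(C)C(C)(C)O2)c(F)c(OC)c1
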